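A direct plan would convert pent-4-en-1-amine A1 into its 4,5-dibromo-1H-pyrrole-2-carboxamide A2, oxidise the alkene in two steps to the α-ketoaldehyde A3, condense A3 with urea A4 under acid to racemic dibromophakellstatin A5, and separate the enantiomers on a chiral column.
Its weakest steps would be:
– the enantiomer separation at the end: no reaction would set the absolute configuration, and half of the most advanced material would be discarded;
– the acid-mediated urea condensation: three rings, four C–N bonds and both aminal centres would be left to one thermodynamic cascade on late material, with hydantoin formation by 1,2-shift and double urea addition as open exits;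
– the two alkene oxidations: they would add no skeletal complexity and would end in a hydrated, self-condensing 1,2-dicarbonyl compound next to a free pyrrole N–H that would have to be used crude.

Plan of the new route
Cuts: the imidazolidinone at NH–CH (amidoalkylation) and at C(=O)–NH2 (NH3 plus isocyanate); the N–C bond at the quaternary carbon through a Hofmann 1,2-shift back to a carboxamide; the CH–C(quaternary) bond by an aldol with formaldehyde; the pyrrole amide bond.
Enabling feature: the ring-fusion carbon shared by the pyrrolidine, pyrazinone and imidazolidinone rings bears N(amide), CH2, the aminal CH and N(urea)–C=O. It is therefore Cα of L-proline: the urea carbonyl is the proline carboxyl carbon with one nitrogen inserted in front of it, and the aminal CH is a hydroxymethyl group in place of the α-H.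
Ring order: pyrrolidine (L-proline) and pyrrole (bought) first, pyrazinone by N,O-aminal closure (step 6), imidazolidinone last (step 7); the tetracycle exists only as the final product.
The weak steps do not arise: no 1,2-dicarbonyl compound is made, no urea is condensed with a carbonyl pair, and the single ring closed under acid can only be cis-fused. The configuration sits on a quaternary carbon from step 2 on and passes through two stereoretentive events, so nothing is resolved.

Key step: step 7

Assumption: the enantiomer drawn in the target SMILES (cis-fused, quaternary aminal carbon R, aminal CH S) is taken to be the levorotatory one, and the route is built on these CIP descriptors and not on the sign. Enolate functionalisation of the proline N,O-acetal and the 1,2-shift are taken to proceed with retention, as is general for both reaction classes.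

Step 1
Reactants: 1 L-proline; 2 pivalaldehyde
Product: 3 (3R,7aS)-3-tert-butyltetrahydro-1H,3H-pyrrolo[1,2-c][1,3]oxazol-1-one
Conditions: 2 (6 equiv), TFA (cat.), pentane, reflux, Dean–Stark, 3 d; Kugelrohr distillation
Reagents that add atoms: none
Why: Acid-catalysed N,O-acetal formation under azeotropic water removal should give the cis-fused bicyclic lactone as one diastereomer under thermodynamic control (tert-butyl on the convex face, cis to the α-H), which stores the proline configuration in the acetal centre (self-regeneration of stereocentres).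

Step 2
Reactants: 3 (3R,7aS)-3-tert-butyltetrahydro-1H,3H-pyrrolo[1,2-c][1,3]oxazol-1-one; 4 formaldehyde
Product: 6 (3R,7aR)-3-tert-butyl-7a-(hydroxymethyl)tetrahydro-1H,3H-pyrrolo[1,2-c][1,3]oxazol-1-one, via lithium (3R)-3-tert-butyl-6,7-dihydro-3H,5H-pyrrolo[1,2-c][1,3]oxazol-1-olate 5 (not isolated)
Conditions: LDA (1.1 equiv), THF, −78 °C; CH2O gas (cracked paraformaldehyde, N2 stream), −78 °C; AcOH, −78 °C → rt
Reagents that add atoms: none
Why: Aldol addition of the bicyclic lithium enolate to monomeric formaldehyde should occur on the convex face cis to tert-butyl, so that CH2OH takes the place of the former α-H with overall retention and the future quaternary aminal carbon is set under control of the acetal centre.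

Step 3
Reactants: 6 (3R,7aR)-3-tert-butyl-7a-(hydroxymethyl)tetrahydro-1H,3H-pyrrolo[1,2-c][1,3]oxazol-1-one
Product: 7 (R)-2-(hydroxymethyl)pyrrolidine-2-carboxamide
Conditions: NH3 (7 M in MeOH), sealed tube, 50 °C; evaporate; H2O/Et2O partition, lyophilise the aqueous phase
Reagents that add atoms: ammonia, N
Why: Aminolysis of the acylal-type lactone (an activated ester) should give the primary amide, the ring-opened N,O-hemiaminal collapsing to pivalaldehyde and the free secondary amine; the quaternary centre has no α-H and cannot epimerise.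

Step 4
Reactants: 8 4,5-dibromo-1H-pyrrole-2-carboxylic acid
Product: 9 4,5-dibromo-1H-pyrrole-2-carbonyl chloride
Conditions: (COCl)2 (1.5 equiv), DMF (cat.), CH2Cl2, 0 °C → rt; evaporate, use crude
Reagents that add atoms: oxalyl chloride, O=C(Cl)C(=O)Cl
Why: Vilsmeier-catalysed acyl chloride formation; the pyrrole N–H, flanked by bromine and deactivated by the acyl group, should not self-acylate in the absence of base.

Step 5
Reactants: 7 (R)-2-(hydroxymethyl)pyrrolidine-2-carboxamide; 9 4,5-dibromo-1H-pyrrole-2-carbonyl chloride
Product: 10 (R)-1-(4,5-dibromo-1H-pyrrole-2-carbonyl)-2-(hydroxymethyl)pyrrolidine-2-carboxamide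
Conditions: 9 (1.5 equiv), NaHCO3, THF/H2O, 0 °C → rt
Reagents that add atoms: none
Why: Schotten–Baumann N-acylation: the secondary amine is the most nucleophilic site despite its neopentyl position, aqueous bicarbonate disfavours ester formation, and any O-acyl isomer would hand its acyl group to the neighbouring nitrogen by O→N shift; no stereocentre is touched.

Step 6
Reactants: 10 (R)-1-(4,5-dibromo-1H-pyrrole-2-carbonyl)-2-(hydroxymethyl)pyrrolidine-2-carboxamide
Product: 13 (5aR)-2,3-dibromo-5-methoxy-10-oxo-5a,6,7,8-tetrahydro-5H,10H-dipyrrolo[1,2-a:1',2'-d]pyrazine-5a-carboxamide (C5 epimers), via (R)-1-(4,5-dibromo-1H-pyrrole-2-carbonyl)-2-formylpyrrolidine-2-carboxamide 11 (not isolated), via (5aR)-2,3-dibromo-5-hydroxy-10-oxo-5a,6,7,8-tetrahydro-5H,10H-dipyrrolo[1,2-a:1',2'-d]pyrazine-5a-carboxamide 12 (not isolated)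
Conditions: Dess–Martin periodinane (1.1 equiv), MeCN, 0 °C → rt; then MeOH, CSA (0.2 equiv), 3 Å MS, rt, same flask
Reagents that add atoms: methanol, CO
Why: Dess–Martin oxidation should give a quaternary, non-enolisable aldehyde that the acidic pyrrole N–H captures at once as the six-membered hemiaminal (6-exo-trig addition to C=O, the usual ring–chain preference of N-(pyrrol-2-ylcarbonyl)-2-aminoaldehydes), and acid-catalysed acetal exchange replaces OH by OMe so that no hydroxyl can capture the isocyanate of step 7; the new aminal centre forms as an epimer mixture that converges in step 7.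

Step 7
Reactants: 13 (5aR)-2,3-dibromo-5-methoxy-10-oxo-5a,6,7,8-tetrahydro-5H,10H-dipyrrolo[1,2-a:1',2'-d]pyrazine-5a-carboxamide
Product: 16 (−)-dibromophakellstatin (quaternary aminal carbon R, aminal CH S), via (5aS)-2,3-dibromo-5a-isocyanato-5-methoxy-5a,6,7,8-tetrahydro-5H,10H-dipyrrolo[1,2-a:1',2'-d]pyrazin-10-one 14 (not isolated), via 1-[(5aR)-2,3-dibromo-5-methoxy-10-oxo-5a,6,7,8-tetrahydro-5H,10H-dipyrrolo[1,2-a:1',2'-d]pyrazin-5a-yl]urea 15 (not isolated)
Conditions: PhI(OAc)2 (1.5 equiv), NH3 (7 M in MeOH, 20 equiv), 0 °C → rt; evaporate; TFA/CH2Cl2 (1:1), rt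
Reagents that add atoms: ammonia, N
Why: Ligand exchange of the primary amide on iodine(III) should give an N-iodanyl amide whose quaternary carbon migrates from C to N with loss of PhI (Hofmann rearrangement; closest known reaction types are iodine(III) Hofmann reactions of N-acyl α-amino amides to gem-diamino derivatives and the PhI(OAc)2/NH3 conversion of primary amides into ureas), so that one nitrogen is inserted between the ring-fusion carbon and the former proline carboxyl carbon to give isocyanate 14. Ammonia adds to 14 to give urea 15; the methoxy group on the neighbouring aminal carbon and the two acylated ring nitrogens leave no internal nucleophile to compete, and amine addition to an isocyanate outruns methanol addition by orders of magnitude. TFA then ionises the N,O-acetal (loss of MeOH) to a cation stabilised by the pyrrole nitrogen, which the terminal urea NH2 captures in a 5-exo-trig amidoalkylation that closes the imidazolidinone; should the pyrazinone open reversibly under acid, the urea-stabilised N-acyliminium ion is re-closed by the pyrrole N–H (6-exo-trig) to the same product. The quaternary aminal centre is substrate-controlled: the migrating carbon keeps its configuration in the 1,2-shift and has no α-H, so it derives unchanged from step 2. The aminal CH is controlled by the ring fusion: a five-membered ring can bridge the C–C bond only cis, so both C5 epimers of 13 converge on one product. The step needs N- rather than O-cyclisation of the urea, which acid secures because the O-alkyl isourea ionises back, and it needs the aminal at the quaternary carbon to survive, which the two acyl-type nitrogens make a poor heterolysis site.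

Compound list
1 | L-proline, (S)-pyrrolidine-2-carboxylic acid | OC(=O)[C@@H]1CCCN1 | starting material
2 | pivalaldehyde (2,2-dimethylpropanal) | CC(C)(C)C=O | starting material
3 | (3R,7aS)-3-tert-butyltetrahydro-1H,3H-pyrrolo[1,2-c][1,3]oxazol-1-one | O=C1O[C@H](C(C)(C)C)N2CCC[C@@H]12 | intermediate
4 | formaldehyde (monomer from paraformaldehyde) | C=O | starting material
5 | lithium (3R)-3-tert-butyl-6,7-dihydro-3H,5H-pyrrolo[1,2-c][1,3]oxazol-1-olate (lithium enolate of 3, not isolated) | [Li+].[O-]C1=C2CCCN2[C@@H](C(C)(C)C)O1 | intermediate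
6 | (3R,7aR)-3-tert-butyl-7a-(hydroxymethyl)tetrahydro-1H,3H-pyrrolo[1,2-c][1,3]oxazol-1-one | O=C1O[C@H](C(C)(C)C)N2CCC[C@@]12CO | intermediate
7 | (R)-2-(hydroxymethyl)pyrrolidine-2-carboxamide | NC(=O)[C@]1(CO)CCCN1 | intermediate
8 | 4,5-dibromo-1H-pyrrole-2-carboxylic acid | OC(=O)c1cc(Br)c(Br)[nH]1 | starting material
9 | 4,5-dibromo-1H-pyrrole-2-carbonyl chloride | ClC(=O)c1cc(Br)c(Br)[nH]1 | intermediate
10 | (R)-1-(4,5-dibromo-1H-pyrrole-2-carbonyl)-2-(hydroxymethyl)pyrrolidine-2-carboxamide | NC(=O)[C@]1(CO)CCCN1C(=O)c1cc(Br)c(Br)[nH]1 | intermediate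
11 | (R)-1-(4,5-dibromo-1H-pyrrole-2-carbonyl)-2-formylpyrrolidine-2-carboxamide (not isolated) | NC(=O)[C@]1(C=O)CCCN1C(=O)c1cc(Br)c(Br)[nH]1 | intermediate
12 | (5aR)-2,3-dibromo-5-hydroxy-10-oxo-5a,6,7,8-tetrahydro-5H,10H-dipyrrolo[1,2-a:1',2'-d]pyrazine-5a-carboxamide (tricyclic pyrrole-N hemiaminal, C5 epimers, not isolated) | NC(=O)[C@]12CCCN1C(=O)c1cc(Br)c(Br)n1C2O | intermediate
13 | (5aR)-2,3-dibromo-5-methoxy-10-oxo-5a,6,7,8-tetrahydro-5H,10H-dipyrrolo[1,2-a:1',2'-d]pyrazine-5a-carboxamide (C5 epimers) | NC(=O)[C@]12CCCN1C(=O)c1cc(Br)c(Br)n1C2OC | intermediate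
14 | (5aS)-2,3-dibromo-5a-isocyanato-5-methoxy-5a,6,7,8-tetrahydro-5H,10H-dipyrrolo[1,2-a:1',2'-d]pyrazin-10-one (same spatial arrangement as 13; not isolated) | O=C=N[C@]12CCCN1C(=O)c1cc(Br)c(Br)n1C2OC | intermediate
15 | 1-[(5aR)-2,3-dibromo-5-methoxy-10-oxo-5a,6,7,8-tetrahydro-5H,10H-dipyrrolo[1,2-a:1',2'-d]pyrazin-5a-yl]urea (not isolated) | NC(=O)N[C@]12CCCN1C(=O)c1cc(Br)c(Br)n1C2OC | intermediate
16 | (−)-dibromophakellstatin (cis-fused tetracycle, quaternary aminal carbon R, aminal CH S) | O=C1N[C@H]2n3c(cc(Br)c3Br)C(=O)N3CCC[C@]23N1 | target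

Step count
Total: 7 steps. Longest linear sequence: 6 steps (1, 2, 3, 5, 6, 7 from L-proline); step 4 is a one-step side branch.

Steps most likely to fail, with fallbacks

1. Step 7. The isocyanate may be captured by methanol or acetate instead of ammonia, or ionisation of the electron-poor N,O-acetal may be so slow that the urea is lost by heterolysis at the quaternary carbon before the ring closes. The fallback changes the order of ring closure and sets out from 10. Silylation of the primary alcohol (TBSCl, imidazole, DMF) would give (R)-2-[(tert-butyldimethylsilyloxy)methyl]-1-(4,5-dibromo-1H-pyrrole-2-carbonyl)pyrrolidine-2-carboxamide F1. The same PhI(OAc)2/NH3 treatment would lead through the isocyanate F2 to the silyloxy urea F3. TBAF would free the ureido alcohol F4, and Dess–Martin oxidation would give the ureido aldehyde F5. In TFA, F5 should condense first with the urea NH2 and then, through the urea-stabilised N-acyliminium ion, with the pyrrole N–H, which returns to the route at 16.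

2. Step 3. The tert-butyl group and the bicyclic frame may shield the lactone carbonyl so that ammonia attacks too slowly, or the liberated amino alcohol may re-condense with pivalaldehyde. The fallback sets out from 6: HCl in MeOH at reflux would cleave the N,O-acetal and esterify to methyl (R)-2-(hydroxymethyl)pyrrolidine-2-carboxylate F6 (as hydrochloride). Its unshielded ester would then be ammonolysed (NH3/MeOH, sealed tube), which returns to the route at 7.

3. Step 2. Formaldehyde may polymerise on the cold solution, or the enolate may decompose before the C–C bond forms, giving low conversion. The fallback sets out from 3 and replaces the aldol by an SN2 alkylation under the same facial control: enolate 5 with benzyl chloromethyl ether would give (3R,7aR)-7a-[(benzyloxy)methyl]-3-tert-butyltetrahydro-1H,3H-pyrrolo[1,2-c][1,3]oxazol-1-one F7. Hydrogenolysis (H2, Pd/C, EtOAc) would then return to the route at 6.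

Further compounds
F1 | step 7 | (R)-2-[(tert-butyldimethylsilyloxy)methyl]-1-(4,5-dibromo-1H-pyrrole-2-carbonyl)pyrrolidine-2-carboxamide | NC(=O)[C@]1(CO[Si](C)(C)C(C)(C)C)CCCN1C(=O)c1cc(Br)c(Br)[nH]1
F2 | step 7 | (S)-{2-[(tert-butyldimethylsilyloxy)methyl]-2-isocyanatopyrrolidin-1-yl}(4,5-dibromo-1H-pyrrol-2-yl)methanone (same spatial arrangement as F1) | O=C=N[C@]1(CO[Si](C)(C)C(C)(C)C)CCCN1C(=O)c1cc(Br)c(Br)[nH]1
F3 | step 7 | 1-{(R)-2-[(tert-butyldimethylsilyloxy)methyl]-1-(4,5-dibromo-1H-pyrrole-2-carbonyl)pyrrolidin-2-yl}urea | NC(=O)N[C@]1(CO[Si](C)(C)C(C)(C)C)CCCN1C(=O)c1cc(Br)c(Br)[nH]1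
F4 | step 7 | 1-[(R)-1-(4,5-dibromo-1H-pyrrole-2-carbonyl)-2-(hydroxymethyl)pyrrolidin-2-yl]urea | NC(=O)N[C@]1(CO)CCCN1C(=O)c1cc(Br)c(Br)[nH]1
F5 | step 7 | 1-[(R)-1-(4,5-dibromo-1H-pyrrole-2-carbonyl)-2-formylpyrrolidin-2-yl]urea | NC(=O)N[C@]1(C=O)CCCN1C(=O)c1cc(Br)c(Br)[nH]1
F6 | step 3 | methyl (R)-2-(hydroxymethyl)pyrrolidine-2-carboxylate | COC(=O)[C@]1(CO)CCCN1
F7 | step 2 | (3R,7aR)-7a-[(benzyloxy)methyl]-3-tert-butyltetrahydro-1H,3H-pyrrolo[1,2-c][1,3]oxazol-1-one | O=C1O[C@H](C(C)(C)C)N2CCC[C@@]12COCc1ccccc1
A1 | direct plan | pent-4-en-1-amine | C=CCCCN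
A2 | direct plan | 4,5-dibromo-N-(pent-4-en-1-yl)-1H-pyrrole-2-carboxamide | C=CCCCNC(=O)c1cc(Br)c(Br)[nH]1
A3 | direct plan | 4,5-dibromo-N-(4,5-dioxopentyl)-1H-pyrrole-2-carboxamide | O=CC(=O)CCCNC(=O)c1cc(Br)c(Br)[nH]1
A4 | direct plan | urea | NC(N)=O
A5 | direct plan | (±)-dibromophakellstatin (cis-fused racemate, both enantiomers written) | O=C1N[C@H]2n3c(cc(Br)c3Br)C(=O)N3CCC[C@]23N1.O=C1N[C@@H]2n3c(cc(Br)c3Br)C(=O)N3CCC[C@@]23N1
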